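Ring C is cut at O1–C8a and C4–C4a. These two bonds start from neighbouring carbons of ring A, and ring A is oxygenated meta to O1, so ring A can enter as an alkoxy-substituted aryne. In the key step the alkoxide of an (S)-β-hydroxy ester adds to 3,5-bis(methoxymethoxy)benzyne at the future C8a and the aryl anion formed at C4a acylates on the ester, closing ring C. The oxygen at C5, beside the triple bond, steers the addition and is removed later via its triflate. The precursors are a silyl aryl triflate from phloroglucinol and a transfer-hydrogenation-derived hydroxy ester, used as its silyl ether; its stereocentre becomes C2 untouched.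

Key step: step 9

Remark on the chemistry (assumption): the hydroxyl of 15 is taken into the key step as its trimethylsilyl ether, made in the same flask, so that fluoride unmasks an alkoxide with no proton donor present; MOM = methoxymethyl, prenyl = 3-methylbut-2-enyl.

Step 1
Reactants: 1 phloroglucinol
Product: 2 3,5-bis(methoxymethoxy)phenol
Conditions: MOMCl (2.0 equiv), iPr2NEt, DMF, 0 °C → rt
Reagents that add atoms: chloromethyl methyl ether (MOMCl), COCCl
Why: Base-mediated O-alkylation with MOMCl (acetal formation) caps two of the three equivalent hydroxyls statistically, and the mono- and tris-ethers are removed by chromatography, a cost accepted at the first step on an inexpensive triol.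

Step 2
Reactants: 2 3,5-bis(methoxymethoxy)phenol
Product: 3 3,5-bis(methoxymethoxy)phenyl N-isopropylcarbamate
Conditions: iPrNCO, Et3N (cat.), CH2Cl2, rt
Reagents that add atoms: isopropyl isocyanate, CC(C)N=C=O
Why: Amine-catalysed addition of the phenol to the isocyanate (carbamate formation) installs the directing group for ortho-metalation.

Step 3
Reactants: 3 3,5-bis(methoxymethoxy)phenyl N-isopropylcarbamate
Product: 6 3,5-bis(methoxymethoxy)-2-(trimethylsilyl)phenyl N-isopropylcarbamate, via N-silyl carbamate 4 (not isolated), via C-silylated N-silyl carbamate 5 (not isolated)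
Conditions: TBSOTf, TMEDA, Et2O, 0 °C → rt; n-BuLi (2 equiv), TMEDA, −78 °C; TMSCl, −78 °C → rt; aq. NaHSO4
Reagents that add atoms: chlorotrimethylsilane, C[Si](C)(C)Cl
Why: Directed ortho-metalation: transient N-silylation prevents fragmentation of the N–H carbamate, n-BuLi/TMEDA then deprotonates C2, the site flanked by the carbamate and a MOM ether (C2 and C6 are equivalent), the aryllithium is quenched by TMSCl, and the N–Si bond is hydrolysed on work-up.

Step 4
Reactants: 6 3,5-bis(methoxymethoxy)-2-(trimethylsilyl)phenyl N-isopropylcarbamate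
Product: 8 3,5-bis(methoxymethoxy)-2-(trimethylsilyl)phenyl trifluoromethanesulfonate, via silyl phenol 7 (not isolated)
Conditions: DBU, Et2NH, MeCN, 40 °C; then PhNTf2, rt
Reagents that add atoms: N-phenylbis(trifluoromethanesulfonimide), O=S(=O)(N(c1ccccc1)S(=O)(=O)C(F)(F)F)C(F)(F)F
Why: DBU triggers E1cB loss of isopropyl isocyanate (trapped by Et2NH as a urea) to give the phenoxide, which is triflated in the same flask by PhNTf2, a sequence mild enough to keep the electron-rich aryl–silicon bond.

Step 5
Reactants: 9 4′-hydroxyacetophenone; 10 prenyl bromide (2.5 equiv)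
Product: 11 1-[4-hydroxy-3,5-bis(3-methylbut-2-enyl)phenyl]ethanone
Conditions: KOH (10% aq.), rt
Reagents that add atoms: none
Why: Ambident phenoxide alkylation: with the para position blocked and the oxygen solvated by water, SN2 attack of the ortho carbons on the primary allylic bromide should install both prenyl groups (C-alkylation), the O-prenyl ether and the mono-prenyl phenol being the expected separable by-products.

Step 6
Reactants: 11 1-[4-hydroxy-3,5-bis(3-methylbut-2-enyl)phenyl]ethanone
Product: 12 1-[4-(methoxymethoxy)-3,5-bis(3-methylbut-2-enyl)phenyl]ethanone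
Conditions: MOMCl, iPr2NEt, CH2Cl2, 0 °C → 40 °C
Reagents that add atoms: chloromethyl methyl ether (MOMCl), COCCl
Why: Williamson-type O-alkylation with MOMCl caps the acidic, hindered phenol so that it can neither be deprotonated in the Claisen step nor add to the aryne later.

Step 7
Reactants: 12 1-[4-(methoxymethoxy)-3,5-bis(3-methylbut-2-enyl)phenyl]ethanone; 13 dimethyl carbonate
Product: 14 methyl 3-[4-(methoxymethoxy)-3,5-bis(3-methylbut-2-enyl)phenyl]-3-oxopropanoate
Conditions: NaH (2.5 equiv), THF, reflux; AcOH quench
Reagents that add atoms: none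
Why: Crossed Claisen condensation: the sodium enolate of the methyl ketone is methoxycarbonylated by the non-enolisable carbonate and the equilibrium is pulled by deprotonation of the β-keto ester.

Step 8
Reactants: 14 methyl 3-[4-(methoxymethoxy)-3,5-bis(3-methylbut-2-enyl)phenyl]-3-oxopropanoate
Product: 15 methyl (S)-3-hydroxy-3-[4-(methoxymethoxy)-3,5-bis(3-methylbut-2-enyl)phenyl]propanoate
Conditions: RuCl[(S,S)-TsDPEN](p-cymene) (1 mol%), HCO2H–Et3N (5:2), CH2Cl2, 30 °C
Reagents that add atoms: none
Why: Noyori asymmetric transfer hydrogenation: the aryl ketone is reduced through the six-membered Ru–H/N–H transition state with the aryl group held by a CH/π contact to the p-cymene ligand, so that the (S,S)-ligand delivers hydride to the Re face and the new carbinol centre should be (S), as with simple aryl ketones, while alkenes and the ester are untouched.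

Step 9
Reactants: 8 3,5-bis(methoxymethoxy)-2-(trimethylsilyl)phenyl trifluoromethanesulfonate (1.5 equiv); 15 methyl (S)-3-hydroxy-3-[4-(methoxymethoxy)-3,5-bis(3-methylbut-2-enyl)phenyl]propanoate
Product: 18 (S)-5,7-bis(methoxymethoxy)-2-[4-(methoxymethoxy)-3,5-bis(3-methylbut-2-enyl)phenyl]chroman-4-one, via silyl ether 16 (not isolated), via aryne 17 (not isolated)
Conditions: 15, Me3SiNMe2, CH2Cl2, rt, then evaporation to dryness; CsF, 18-crown-6, THF, 0 °C → rt, 8 added over several hours
Reagents that add atoms: none
Why: Proposed new method: fluoride removes the O-silyl group of 16 to give a cesium alkoxide with no proton donor at hand and, by attack at the aryl silicon of 8 with loss of triflate, releases aryne 17; the alkoxide adds to the aryne carbon remote from the neighbouring methoxymethoxy group, the aryl anion formed beside that oxygen attacks the ester carbonyl, and the expelled methoxide is taken up as methoxytrimethylsilane, which relays the desilylation. The closest known reaction type is the fluoride-mediated annulation of arynes with salicylate esters to xanthones, in which a phenoxide adds and the aryl anion is captured by the ester; a secondary alkoxide carrying an ester with α-hydrogens has not been shown in this role. Ring C closes by 6-exo-trig attack of the C4a carbanion on the ester carbon. No stereocentre is created: C2 is the carbinol carbon of 15 and keeps its (S) configuration because its C–O bond is never broken. The step needs one regiochemistry of addition, secured by the inductively withdrawing alkoxy group next to the triple bond (attack at the distal carbon, charge on the proximal one), and it needs acylation to outrun protonation of the aryl anion, retro-aldol cleavage of the alkoxide and base-induced opening of the product, which the aprotic medium, the silyl ether, slow addition of 8 and low temperature are meant to secure.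

Step 10
Reactants: 18 (S)-5,7-bis(methoxymethoxy)-2-[4-(methoxymethoxy)-3,5-bis(3-methylbut-2-enyl)phenyl]chroman-4-one
Product: 19 (S)-5-hydroxy-7-(methoxymethoxy)-2-[4-(methoxymethoxy)-3,5-bis(3-methylbut-2-enyl)phenyl]chroman-4-one
Conditions: MgBr2·OEt2 (3 equiv), CH2Cl2–Et2O, 0 °C → rt; aq. NH4Cl
Reagents that add atoms: none
Why: Chelation-controlled Lewis-acid cleavage of an aryl alkoxymethyl ether: magnesium bound between the C4 carbonyl oxygen and O5 activates only the peri acetal toward bromide, whereas the acetals at C7 and C4′ have no chelating neighbour and the medium is aprotic, so the prenyl groups and C2 should not be affected.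

Step 11
Reactants: 19 (S)-5-hydroxy-7-(methoxymethoxy)-2-[4-(methoxymethoxy)-3,5-bis(3-methylbut-2-enyl)phenyl]chroman-4-one
Product: 20 (S)-7-(methoxymethoxy)-2-[4-(methoxymethoxy)-3,5-bis(3-methylbut-2-enyl)phenyl]-4-oxochroman-5-yl trifluoromethanesulfonate
Conditions: Tf2O (1.3 equiv), pyridine, CH2Cl2, −10 °C → rt
Reagents that add atoms: trifluoromethanesulfonic anhydride, O=S(=O)(OS(=O)(=O)C(F)(F)F)C(F)(F)F
Why: O-Sulfonylation of the hydrogen-bonded C5 phenol, the only free hydroxyl in 19, with Tf2O and pyridine gives the aryl triflate under conditions too weakly basic to open the chromanone ring.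

Step 12
Reactants: 20 (S)-7-(methoxymethoxy)-2-[4-(methoxymethoxy)-3,5-bis(3-methylbut-2-enyl)phenyl]-4-oxochroman-5-yl trifluoromethanesulfonate
Product: 21 (S)-7-(methoxymethoxy)-2-[4-(methoxymethoxy)-3,5-bis(3-methylbut-2-enyl)phenyl]chroman-4-one
Conditions: Pd(OAc)2 (5 mol%), dppf (6 mol%), Et3N·HCO2H (3 equiv), DMF, 60 °C
Reagents that add atoms: none
Why: Palladium-catalysed formate reduction of an aryl triflate: oxidative addition of the activated C5–O bond to zerovalent palladium, exchange with formate, loss of CO2 and C–H reductive elimination, run in a near-neutral formate buffer so that the trisubstituted alkenes are not reduced and C2 is not epimerised by ring opening.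

Step 13
Reactants: 21 (S)-7-(methoxymethoxy)-2-[4-(methoxymethoxy)-3,5-bis(3-methylbut-2-enyl)phenyl]chroman-4-one
Product: 22 (S)-7-hydroxy-2-[4-hydroxy-3,5-bis(3-methylbut-2-enyl)phenyl]chroman-4-one
Conditions: 3 M aq. HCl, MeOH, 45 °C
Reagents that add atoms: none
Why: Acid-catalysed acetal solvolysis (MOM removal) frees both phenols under mild conditions chosen to keep the prenyl groups from cyclising onto the adjacent phenol, and acid, unlike base, does not open the flavanone ring, so C2 should stay (S).

Compound list

1 | phloroglucinol (benzene-1,3,5-triol) | Oc1cc(O)cc(O)c1 | starting material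
2 | 3,5-bis(methoxymethoxy)phenol | COCOc1cc(O)cc(OCOC)c1 | intermediate
3 | 3,5-bis(methoxymethoxy)phenyl N-isopropylcarbamate | COCOc1cc(OCOC)cc(OC(=O)NC(C)C)c1 | intermediate
4 | 3,5-bis(methoxymethoxy)phenyl N-(tert-butyldimethylsilyl)-N-isopropylcarbamate (formed in the flask of step 3) | COCOc1cc(OCOC)cc(OC(=O)N(C(C)C)[Si](C)(C)C(C)(C)C)c1 | intermediate
5 | 3,5-bis(methoxymethoxy)-2-(trimethylsilyl)phenyl N-(tert-butyldimethylsilyl)-N-isopropylcarbamate (formed in the flask of step 3) | COCOc1cc(OCOC)c([Si](C)(C)C)c(OC(=O)N(C(C)C)[Si](C)(C)C(C)(C)C)c1 | intermediate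
6 | 3,5-bis(methoxymethoxy)-2-(trimethylsilyl)phenyl N-isopropylcarbamate | COCOc1cc(OCOC)c([Si](C)(C)C)c(OC(=O)NC(C)C)c1 | intermediate
7 | 3,5-bis(methoxymethoxy)-2-(trimethylsilyl)phenol (formed as its DBU salt in the flask of step 4) | COCOc1cc(OCOC)c([Si](C)(C)C)c(O)c1 | intermediate
8 | 3,5-bis(methoxymethoxy)-2-(trimethylsilyl)phenyl trifluoromethanesulfonate | COCOc1cc(OCOC)c([Si](C)(C)C)c(OS(=O)(=O)C(F)(F)F)c1 | intermediate
9 | 4′-hydroxyacetophenone (1-(4-hydroxyphenyl)ethanone) | CC(=O)c1ccc(O)cc1 | starting material
10 | prenyl bromide (1-bromo-3-methylbut-2-ene) | CC(C)=CCBr | starting material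
11 | 1-[4-hydroxy-3,5-bis(3-methylbut-2-enyl)phenyl]ethanone | CC(=O)c1cc(CC=C(C)C)c(O)c(CC=C(C)C)c1 | intermediate
12 | 1-[4-(methoxymethoxy)-3,5-bis(3-methylbut-2-enyl)phenyl]ethanone | CC(=O)c1cc(CC=C(C)C)c(OCOC)c(CC=C(C)C)c1 | intermediate
13 | dimethyl carbonate | COC(=O)OC | starting material
14 | methyl 3-[4-(methoxymethoxy)-3,5-bis(3-methylbut-2-enyl)phenyl]-3-oxopropanoate | COC(=O)CC(=O)c1cc(CC=C(C)C)c(OCOC)c(CC=C(C)C)c1 | intermediate
15 | methyl (S)-3-hydroxy-3-[4-(methoxymethoxy)-3,5-bis(3-methylbut-2-enyl)phenyl]propanoate | COC(=O)C[C@H](O)c1cc(CC=C(C)C)c(OCOC)c(CC=C(C)C)c1 | intermediate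
16 | methyl (S)-3-[4-(methoxymethoxy)-3,5-bis(3-methylbut-2-enyl)phenyl]-3-(trimethylsilyloxy)propanoate (formed in the flask of step 9) | COC(=O)C[C@H](O[Si](C)(C)C)c1cc(CC=C(C)C)c(OCOC)c(CC=C(C)C)c1 | intermediate
17 | 3,5-bis(methoxymethoxy)benzyne (1,2-didehydro-3,5-bis(methoxymethoxy)benzene; formed in the flask of step 9) | COCOC1=CC#CC(OCOC)=C1 | intermediate
18 | (S)-5,7-bis(methoxymethoxy)-2-[4-(methoxymethoxy)-3,5-bis(3-methylbut-2-enyl)phenyl]chroman-4-one | CC(C)=CCc1cc([C@@H]2CC(=O)c3c(OCOC)cc(OCOC)cc3O2)cc(CC=C(C)C)c1OCOC | intermediate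
19 | (S)-5-hydroxy-7-(methoxymethoxy)-2-[4-(methoxymethoxy)-3,5-bis(3-methylbut-2-enyl)phenyl]chroman-4-one | CC(C)=CCc1cc([C@@H]2CC(=O)c3c(O)cc(OCOC)cc3O2)cc(CC=C(C)C)c1OCOC | intermediate
20 | (S)-7-(methoxymethoxy)-2-[4-(methoxymethoxy)-3,5-bis(3-methylbut-2-enyl)phenyl]-4-oxochroman-5-yl trifluoromethanesulfonate | CC(C)=CCc1cc([C@@H]2CC(=O)c3c(OS(=O)(=O)C(F)(F)F)cc(OCOC)cc3O2)cc(CC=C(C)C)c1OCOC | intermediate
21 | (S)-7-(methoxymethoxy)-2-[4-(methoxymethoxy)-3,5-bis(3-methylbut-2-enyl)phenyl]chroman-4-one | CC(C)=CCc1cc([C@@H]2CC(=O)c3ccc(OCOC)cc3O2)cc(CC=C(C)C)c1OCOC | intermediate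
22 | (S)-7-hydroxy-2-[4-hydroxy-3,5-bis(3-methylbut-2-enyl)phenyl]chroman-4-one | CC(C)=CCc1cc([C@@H]2CC(=O)c3ccc(O)cc3O2)cc(CC=C(C)C)c1O | target

Total step count: 13.
Longest linear sequence: 9 steps (steps 5–8, then 9–13; the branch through steps 1–4 and 9–13 is equally long).

Steps most likely to fail

Step 9. The aryl anion may be protonated before it acylates, the alkoxide may fragment by retro-aldol cleavage, or the product may be opened by base with loss of configuration at C2. The fallback uses known chemistry and needs no aryne. It sets out from 14 and 2. Reduction of 14 under the conditions of step 8 with the enantiomeric catalyst RuCl[(R,R)-TsDPEN](p-cymene) should give methyl (R)-3-hydroxy-3-[4-(methoxymethoxy)-3,5-bis(3-methylbut-2-enyl)phenyl]propanoate F1. Mitsunobu etherification of F1 with phenol 2 (PPh3, DIAD, toluene, 0 °C) inverts the carbinol carbon and should give methyl (S)-3-[3,5-bis(methoxymethoxy)phenoxy]-3-[4-(methoxymethoxy)-3,5-bis(3-methylbut-2-enyl)phenyl]propanoate F2. Saponification (LiOH, THF–H2O, 0 °C) gives (S)-3-[3,5-bis(methoxymethoxy)phenoxy]-3-[4-(methoxymethoxy)-3,5-bis(3-methylbut-2-enyl)phenyl]propanoic acid F3. Intramolecular Friedel–Crafts acylation through the mixed anhydride (TFAA, CH2Cl2, 0 °C) closes ring C at either of the two equivalent positions ortho to the ether oxygen of the phloroglucinol-type ring, and the route is rejoined at 18.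

Step 10. Site selectivity of the acetal cleavage may be lost (the C7 or C4′ acetal is also cleaved) or the cleavage may stall. The fallback sets out from 18 and separates the hydroxyls by their reactivity instead. Treatment with 3 M aq. HCl in MeOH at 45 °C removes all three acetals to give (S)-5,7-dihydroxy-2-[4-hydroxy-3,5-bis(3-methylbut-2-enyl)phenyl]chroman-4-one F4. MOMCl (2.2 equiv) and iPr2NEt in CH2Cl2 at 0 °C then protect the hydroxyls at C7 and C4′ and leave the hydrogen-bonded C5 hydroxyl free, which rejoins the route at 19.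

Step 5. O-Alkylation may compete with C-alkylation and the second C-alkylation may stall, so that little doubly prenylated phenol is formed. The fallback sets out from 9 and builds the two aryl–prenyl bonds by cross-coupling. Bromination (Br2, AcOH, rt) gives 1-(3,5-dibromo-4-hydroxyphenyl)ethanone F5. MOMCl and iPr2NEt in CH2Cl2 give 1-[3,5-dibromo-4-(methoxymethoxy)phenyl]ethanone F6. Twofold Stille coupling with tributyl(3-methylbut-2-enyl)stannane (Pd(PPh3)4, DMF, 90 °C) should transfer the prenyl group through its unsubstituted terminus and rejoin the route at 12.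

Further compounds

F1 | step 9 | methyl (R)-3-hydroxy-3-[4-(methoxymethoxy)-3,5-bis(3-methylbut-2-enyl)phenyl]propanoate | COC(=O)C[C@@H](O)c1cc(CC=C(C)C)c(OCOC)c(CC=C(C)C)c1
F2 | step 9 | methyl (S)-3-[3,5-bis(methoxymethoxy)phenoxy]-3-[4-(methoxymethoxy)-3,5-bis(3-methylbut-2-enyl)phenyl]propanoate | COC(=O)C[C@H](Oc1cc(OCOC)cc(OCOC)c1)c1cc(CC=C(C)C)c(OCOC)c(CC=C(C)C)c1
F3 | step 9 | (S)-3-[3,5-bis(methoxymethoxy)phenoxy]-3-[4-(methoxymethoxy)-3,5-bis(3-methylbut-2-enyl)phenyl]propanoic acid | OC(=O)C[C@H](Oc1cc(OCOC)cc(OCOC)c1)c1cc(CC=C(C)C)c(OCOC)c(CC=C(C)C)c1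
F4 | step 10 | (S)-5,7-dihydroxy-2-[4-hydroxy-3,5-bis(3-methylbut-2-enyl)phenyl]chroman-4-one | CC(C)=CCc1cc([C@@H]2CC(=O)c3c(O)cc(O)cc3O2)cc(CC=C(C)C)c1O
F5 | step 5 | 1-(3,5-dibromo-4-hydroxyphenyl)ethanone | CC(=O)c1cc(Br)c(O)c(Br)c1
F6 | step 5 | 1-[3,5-dibromo-4-(methoxymethoxy)phenyl]ethanone | CC(=O)c1cc(Br)c(OCOC)c(Br)c1
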